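## The problem

The target joins a (2S)-naringenin unit and a (2R,3R)-aromadendrin (dihydrokaempferol) unit by a biaryl bond between C3' and C3''' of the two rings B, each of these carbons lying ortho to a phenolic hydroxyl. Both halves have the same carbon skeleton and the same spatial arrangement at C2 and C2'' (the descriptors differ only because of the extra oxygen), and they differ solely in the C3'' hydroxyl, which is trans to the C2'' aryl group. C2 and C2'' sit on opposite sides of the biaryl and cannot influence each other, so each must be set by a reagent, whereas C3'' can be controlled by C2'', because an oxidant reaches ring C anti to the aryl group and the trans isomer is the more stable one. The flavanone ring C opens by retro-oxa-Michael reaction as soon as C3 is enolised under base, which scrambles C2; the dihydroflavonol epimerises and dehydrogenates easily; six free phenols are air-sensitive. The phenols therefore stay masked to the end, and strong base is excluded once C4 is a carbonyl. The feature that makes the key step possible is that in each ring C the oxygen O1 is bound to C8a of ring A, directly ortho to C4a, which carries the C4–C3–C2 chain, while C2 is a secondary benzylic carbinol carbon. Ring C can thus be closed by forming the O1–C8a aryl–oxygen bond from a C2 alcohol and a C8a bromide, after C2 has been set by asymmetric reduction of an aryl ketone and without breaking any bond to C2. Because the skeleton is twofold, this can be done on both halves at once; the price is that the single C3'' hydroxyl must later be placed on one of two identical units.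

## Retrosynthesis

**Protecting groups.** The six phenols of 18 are traced back to the hexabenzyl ether 17. This asks only for one neutral hydrogenolysis at the end. Benzyl ethers tolerate hydroxide, copper hydride, formic acid/amine, carbonate at 70 °C, DDQ and silyl triflate, which covers every condition of the route.

**C3''–O bond.** Removing the C3'' hydroxyl from 17 gives the C2-symmetric bis-flavanone 14. The forward step is a Rubottom oxidation through the mono silyl enol ether 15 and the silyloxy epoxide 16, in which C2'' directs the oxidant to the opposite face. The neighbouring cut, carrying the C3'' oxygen from the start, would need an unsymmetrical biaryl and two separate chain syntheses, roughly doubling the early part. The chosen cut instead pays with a statistical choice between two identical ketones, in a step whose products differ in polarity and whose unchanged starting material can be recycled.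

**C4=O bonds.** Both carbonyl oxygens are removed next: 14 comes from the bis-flavan-4-ol 13 and this from the bis-flavan 12. C4 is benzylic to ring A and flanked by the ortho and para oxygens at C5, C7 and O1, so hydride abstraction there is favoured. Keeping C4 as a methylene until after ring closure means that no enolisable ketone, and hence no retro-oxa-Michael pathway, exists while carbonate base is used. The forward reaction must prefer C4 over the C2–H bond.

**O1–C8a bonds (key disconnection).** Cutting both aryl–oxygen bonds of 12 gives the acyclic (1S,1'S)-diol 11, which carries a bromine at each future C8a. The neighbouring cut at C2–O1 (phenol plus activated carbinol) would break a bond to the stereocentre at a p-alkoxybenzylic carbon that ionises easily. The chosen cut leaves that centre alone. The precursor loses both heterocycles and becomes two identical arms on a biaryl. The forward reaction must close two six-membered rings by palladium-catalysed C–O coupling with retention.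

**C2–H bonds and chain saturation.** Diol 11 comes from the bis-ketone 10 by asymmetric transfer hydrogenation of two aryl alkyl ketones, the best-behaved substrate class for that reaction. Ketone 10 comes from the bis-enone 9 by conjugate reduction. The forward reactions must leave the aryl bromides and benzyl ethers untouched.

**C3–C4 bonds.** The two enone double bonds of 9 are cut to the diacetyl biaryl 8 and two molecules of aldehyde 4. Placing the ketone on ring B (retro-chalcone orientation) is what turns C2 into a ketone-reduction problem. The forward reaction is a twofold Claisen–Schmidt condensation.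

**Biaryl bond.** Biaryl 8 is cut at its central bond into the bromo ketone 6 and the pinacol boronate 7. Boronate 7 is itself made from 6 by Miyaura borylation, so one batch of 6 is divided and supplies both coupling partners. Ketone 6 is the benzyl ether of commercial 5. Making the biaryl bond after the acetyl groups are in place avoids a Friedel–Crafts acylation in the presence of benzyl ethers, and a cross-coupling of two isolated partners keeps the stoichiometry of the biaryl formation under control.

**Ring A aldehyde.** Aldehyde 4 loses its formyl group to give the dibenzyl ether 2, via the iminium salt 3 of a Vilsmeier–Haack formylation. Ether 2 comes from commercial 1. The bromine of 1 is meta to both oxygens, which is exactly the C8a position, and the formylation must go ortho to bromine.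

## Roads not taken

Alternative 1: The cut is O1–C2 in both rings C, with the C3 oxygen and the configuration at C2 and C3 coming from an oxirane. Forward, the bis-chalcone A1 (normal chalcone orientation, MOM-protected 2'-hydroxyl) would be epoxidised at both enone double bonds with H2O2 under poly-L-leucine (Juliá–Colonna epoxidation) to the bis-epoxy ketone A2. MOM removal and 6-endo opening of each oxirane at the benzylic carbon would give the doubly hydroxylated dimer A3, and one of its two C3 hydroxyls would then be removed.
- Merits: four stereocentres are set by a catalyst in one operation, the trans-dihydroflavonol arises in its native oxidation state, C4 never needs oxidising, and the route is shorter than the chosen one.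
- Weak points: the ring A ketone of A1 has two ortho oxygens, is twisted out of conjugation and is a poor substrate for the polymeric catalyst, which must also act twice on a large dimer. The oxirane opening competes with 5-exo closure and with ionisation at the p-alkoxybenzylic carbon. The final deoxygenation chooses statistically between two identical hydroxyls, destroys a stereocentre that was just made, and passes through a flavanone enolate or ketyl that can expel the aryloxide.
- Comparison: both plans contain one statistical step. The chosen plan places its statistical step as an addition controlled by C2'' and keeps every carbonyl out of ring C during ring closure. It accepts several more steps for that.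

Alternative 2: The cut is C2–C1' on both sides. Forward, the diboronic acid A4 would add twice to 5,7-bis(benzyloxy)chromone A5 under [RhCl(C2H4)2]2 and a chiral diene (monovalent rhodium), giving A6 directly; A6 is identical with 14 of the chosen route.
- Merits: this is the most convergent plan. It reaches the bis-flavanone in roughly half the steps and needs no ring closure and no C4 oxidation; in step economy it is clearly better.
- Weak points: a chromone with two donor oxygens on ring A is a reluctant acceptor. The electron-rich diboronic acid must react at both ends, and protodeboronation of one end gives a mono-adduct that is hard to separate. The flavanone forms under aqueous base, where ring opening erodes C2. The statistical hydroxylation at C3'' remains.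
- Comparison: the chosen plan sets against this that its two stereocentres come from ketone transfer hydrogenation, which is insensitive to the ring A pattern, and that no flavanone exists until all basic steps are over.

Alternative 3: The cut is C2–C3 on both sides. Forward, the bis(diazoketone) A7 would be decomposed by Rh2(PTTL)4 (divalent rhodium; enantiomer matched to the required 2S,2''S configuration), and each carbenoid would insert into a C–H bond of the neighbouring O-benzylic methylene to give A8.
- Merits: ring, C–C bond and stereocentre form together, the C4 carbonyl is present from the start, and the redox count is the lowest of all plans.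
- Weak points: an acceptor-only carbenoid sits next to an ether oxygen, so a five-membered oxonium ylide with Stevens shift can compete with insertion. Insertion must form a six-membered ring where five is normally preferred. Enantiocontrol for this carbenoid class on a 2,4,6-trioxygenated aryl ketone is uncertain, and every failure is doubled. Silyl ethers on ring A and a diazoketone from a hindered benzoic acid add their own steps. The product is again a flavanone that needs the same statistical hydroxylation.
- Comparison: this road is better in redox economy. The chosen plan relies only on established reaction classes for ring closure and for the stereocentres.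

Key step: step 9

Assumption: the 3',3'''-biaryl axis has only one ortho substituent on each ring and is taken to rotate freely, so 18 has three stereocentres and no axial configuration to control; 1 and 5 are taken as commercial.

## Route

Step 1
Reactants: 1 5-bromoresorcinol
Product: 2 1,3-bis(benzyloxy)-5-bromobenzene
Conditions: BnBr, K2CO3, DMF, 60 °C
Reagents that add atoms: benzyl bromide, BrCc1ccccc1
Why: Williamson etherification of both phenols; carbonate is basic enough for a resorcinol and the aryl bromide is inert.

Step 2
Reactants: 2 1,3-bis(benzyloxy)-5-bromobenzene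
Product: 4 2,4-bis(benzyloxy)-6-bromobenzaldehyde, via aryl iminium salt 3 (not isolated)
Conditions: POCl3, DMF, 0 → 80 °C; then ice–water
Reagents that add atoms: N,N-dimethylformamide, CN(C)C=O; water, O
Why: Vilsmeier–Haack formylation; the position between bromine and one benzyloxy group is ortho and para to the two donors and is the usual main site for 1-bromo-3,5-dialkoxybenzenes. The minor isomer formylated between the two ethers should be removable by crystallisation.

Step 3
Reactants: 5 1-(3-bromo-4-hydroxyphenyl)ethan-1-one
Product: 6 1-[4-(benzyloxy)-3-bromophenyl]ethan-1-one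
Conditions: BnBr, K2CO3, acetone, reflux
Reagents that add atoms: benzyl bromide, BrCc1ccccc1
Why: Williamson etherification of a phenol acidified by the para acetyl group; the methyl ketone is not alkylated under carbonate.

Step 4
Reactants: 6 1-[4-(benzyloxy)-3-bromophenyl]ethan-1-one
Product: 7 1-[4-(benzyloxy)-3-(4,4,5,5-tetramethyl-1,3,2-dioxaborolan-2-yl)phenyl]ethan-1-one
Conditions: B2pin2 (1.1 equiv), PdCl2(dppf) (cat.), KOAc, 1,4-dioxane, 85 °C
Reagents that add atoms: bis(pinacolato)diboron, CC1(C)OB(OC1(C)C)B1OC(C)(C)C(C)(C)O1
Why: Miyaura borylation of an aryl bromide; acetate is too weak a base to drive Suzuki coupling of 7 with unreacted 6, so the boronate can be isolated, and the methyl ketone and benzyl ether are inert. Half of the batch of 6 is used here and the other half is kept for step 5.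

Step 5
Reactants: 7 1-[4-(benzyloxy)-3-(4,4,5,5-tetramethyl-1,3,2-dioxaborolan-2-yl)phenyl]ethan-1-one; 6 1-[4-(benzyloxy)-3-bromophenyl]ethan-1-one
Product: 8 5,5'-diacetyl-2,2'-bis(benzyloxy)biphenyl
Conditions: Pd(PPh3)4 (cat.), aq K2CO3, 1,2-dimethoxyethane, 85 °C
Reagents that add atoms: none
Why: Suzuki–Miyaura cross-coupling of one equivalent of boronate 7 with one equivalent of bromide 6 forms the central biaryl bond; each ring carries only one ortho substituent at the new bond, and the acetyl groups tolerate aqueous carbonate.

Step 6
Reactants: 8 5,5'-diacetyl-2,2'-bis(benzyloxy)biphenyl; 4 2,4-bis(benzyloxy)-6-bromobenzaldehyde (2.2 equiv)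
Product: 9 (2E,2'E)-bis-enone (retro-chalcone dimer)
Conditions: KOH, EtOH/THF, rt
Reagents that add atoms: none
Why: Twofold Claisen–Schmidt condensation; 4 has no α-hydrogen, each methyl ketone enolate adds and the aldol dehydrates to the conjugated (E)-enone. Aryl bromides and benzyl ethers are inert to hydroxide at room temperature.

Step 7
Reactants: 9 (2E,2'E)-bis-enone
Product: 10 saturated bis(3-arylpropan-1-one) diketone
Conditions: [(Ph3P)CuH]6, H2O, THF/toluene, rt; then air, aq NH4Cl
Reagents that add atoms: none
Why: Copper hydride conjugate reduction; the soft hydride adds to the β-carbon, water protonates the copper enolate, and the reagent leaves aryl bromides, benzyl ethers and the resulting ketones alone.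

Step 8
Reactants: 10 saturated diketone
Product: 11 (1S,1'S)-diol (open-chain dibromide)
Conditions: RuCl(p-cymene)[(S,S)-TsDPEN] (cat.), HCO2H/Et3N (5:2), CH2Cl2, 30 °C
Reagents that add atoms: none
Why: Noyori-type asymmetric transfer hydrogenation; with the (S,S) ligand an aryl alkyl ketone is reduced from the face that gives the (S)-carbinol, the CH2CH2Ar chain playing the role of the methyl group of acetophenone. The two reductions are independent, so a wrong event ends up mainly in the meso (1R,1'S) diastereomer, which is separable and leaves 11 enriched (Horeau-type amplification).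

Step 9
Reactants: 11 (1S,1'S)-diol
Product: 12 (2S,2''S)-hexakis(benzyloxy)-3',3'''-biflavan
Conditions: Pd(OAc)2 (cat.), 2-(di-tert-butylphosphino)-1,1'-binaphthyl (cat.), Cs2CO3, toluene, 70 °C
Reagents that add atoms: none
Why: Pd(OAc)2 is reduced in situ to zerovalent palladium, which inserts into each C8a–Br bond; carbonate-assisted exchange of bromide for the C2 alkoxide gives a seven-membered aryl palladium alkoxide, and C–O reductive elimination releases the chroman and regenerates zerovalent palladium. The closest known reaction type is the palladium-catalysed intramolecular etherification of aryl bromides by secondary alcohols, which is established for chromans and flavans. Ring C and ring C'' each close as a six-membered ring by attack of the side-chain oxygen on the ortho aryl carbon (6-exo with respect to the aryl–palladium bond), as two independent events on arms that are far apart. No stereocentre is created: the carbinol C–O bond is never broken, so C2 and C2'' keep the S configuration set in step 8. The step needs reductive elimination to beat β-hydride elimination of the benzylic palladium alkoxide, which would return the aryl ketone and reduce the C–Br bond, and to beat intermolecular coupling. The bulky, electron-rich di-tert-butylphosphino biaryl ligand makes the palladium centre crowded and low-coordinate, which speeds reductive elimination; the six-membered ring size and moderate dilution favour cyclisation, and both benzyloxy groups are meta to C8a and so do not deactivate that carbon. Benzyl ethers and the biaryl are inert to Cs2CO3 in toluene at this temperature.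

Step 10
Reactants: 12 (2S,2''S)-hexakis(benzyloxy)-3',3'''-biflavan
Product: 13 (2S,2''S)-hexakis(benzyloxy)-3',3'''-biflavan-4,4''-diol (epimers at C4 and C4'')
Conditions: DDQ, CH2Cl2/H2O, 0 °C → rt
Reagents that add atoms: water, O
Why: DDQ benzylic oxidation by hydride abstraction; the C4 cation is stabilised by the oxygens at C5, C7 and O1 (a 2,4,6-trioxygenated benzylic cation) and is trapped by water, as known for benzyl-protected flavans and flavan-3-ols. The C2–H bond has only the single para oxygen of ring B to help it, and aryl benzyl ethers are not attacked; the configuration at C4 is irrelevant.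

Step 11
Reactants: 13 biflavan-4,4''-diol
Product: 14 (2S,2''S)-hexa-O-benzyl-3',3'''-binaringenin
Conditions: Dess–Martin periodinane, CH2Cl2, rt
Reagents that add atoms: none
Why: Dess–Martin oxidation of two secondary benzylic alcohols under neutral, non-enolising conditions, so the new flavanones do not ring-open and C2 and C2'' are untouched.

Step 12
Reactants: 14 (2S,2''S)-hexa-O-benzyl-3',3'''-binaringenin
Product: 17 hexa-O-benzyl ether of the target, via mono silyl enol ether 15 (not isolated), via silyloxy epoxide 16 (not isolated)
Conditions: TMSOTf (0.9 equiv), Et3N, CH2Cl2, −20 °C; DMDO, acetone/CH2Cl2, −40 → 0 °C; then 1 M HCl, THF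
Reagents that add atoms: dimethyldioxirane, CC1(C)OO1
Why: Rubottom oxidation, a known route from flavanones to trans-3-hydroxyflavanones; soft enolisation with silyl triflate and amine avoids a free enolate that could expel the aryloxide, and the limiting amount of triflate enolises on average one of the two identical ketones. DMDO epoxidises the enol ether anti to the C2'' aryl group, so hydrolysis gives the 2'',3''-trans ketol with C2'' unchanged, which is (2''R,3''R). Unchanged 14 is recovered and recycled, and the doubly hydroxylated dimer (A3 of Alternative 1) is separated by its higher polarity.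

Step 13
Reactants: 17 hexa-O-benzyl ether of the target
Product: 18 (2S)-naringenin-(3'→3''')-(2R,3R)-aromadendrin (the target)
Conditions: H2 (1 atm), Pd/C, EtOAc/MeOH, rt
Reagents that add atoms: none
Why: Hydrogenolysis of six aryl benzyl ethers under neutral conditions; the aryl ketones conjugated to ring A, the ketol and the C2–O1 bonds of flavanones are normally retained at atmospheric pressure, so C2, C2'' and C3'' are not disturbed.

## Compound list

1 | 5-bromobenzene-1,3-diol (5-bromoresorcinol) | Oc1cc(O)cc(Br)c1 | starting material
2 | 1,3-bis(benzyloxy)-5-bromobenzene | Brc1cc(OCc2ccccc2)cc(OCc2ccccc2)c1 | intermediate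
3 | {[2,4-bis(benzyloxy)-6-bromophenyl]methylidene}dimethyliminium dichlorophosphate (formed in situ) | C[N+](C)=Cc1c(Br)cc(OCc2ccccc2)cc1OCc1ccccc1.[O-]P(Cl)(Cl)=O | intermediate
4 | 2,4-bis(benzyloxy)-6-bromobenzaldehyde | O=Cc1c(Br)cc(OCc2ccccc2)cc1OCc1ccccc1 | intermediate
5 | 1-(3-bromo-4-hydroxyphenyl)ethan-1-one | CC(=O)c1ccc(O)c(Br)c1 | starting material
6 | 1-[4-(benzyloxy)-3-bromophenyl]ethan-1-one | CC(=O)c1ccc(OCc2ccccc2)c(Br)c1 | intermediate
7 | 1-[4-(benzyloxy)-3-(4,4,5,5-tetramethyl-1,3,2-dioxaborolan-2-yl)phenyl]ethan-1-one | CC(=O)c1ccc(OCc2ccccc2)c(B2OC(C)(C)C(C)(C)O2)c1 | intermediate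
8 | 1,1'-[6,6'-bis(benzyloxy)biphenyl-3,3'-diyl]di(ethan-1-one) (5,5'-diacetyl-2,2'-bis(benzyloxy)biphenyl) | CC(=O)c1ccc(OCc2ccccc2)c(-c2cc(C(C)=O)ccc2OCc2ccccc2)c1 | intermediate
9 | (2E,2'E)-1,1'-[6,6'-bis(benzyloxy)biphenyl-3,3'-diyl]bis{3-[2,4-bis(benzyloxy)-6-bromophenyl]prop-2-en-1-one} | O=C(/C=C/c1c(Br)cc(OCc2ccccc2)cc1OCc1ccccc1)c1ccc(OCc2ccccc2)c(-c2cc(C(=O)/C=C/c3c(Br)cc(OCc4ccccc4)cc3OCc3ccccc3)ccc2OCc2ccccc2)c1 | intermediate
10 | 1,1'-[6,6'-bis(benzyloxy)biphenyl-3,3'-diyl]bis{3-[2,4-bis(benzyloxy)-6-bromophenyl]propan-1-one} | O=C(CCc1c(Br)cc(OCc2ccccc2)cc1OCc1ccccc1)c1ccc(OCc2ccccc2)c(-c2cc(C(=O)CCc3c(Br)cc(OCc4ccccc4)cc3OCc3ccccc3)ccc2OCc2ccccc2)c1 | intermediate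
11 | (1S,1'S)-1,1'-[6,6'-bis(benzyloxy)biphenyl-3,3'-diyl]bis{3-[2,4-bis(benzyloxy)-6-bromophenyl]propan-1-ol} | O[C@@H](CCc1c(Br)cc(OCc2ccccc2)cc1OCc1ccccc1)c1ccc(OCc2ccccc2)c(-c2cc([C@H](CCc3c(Br)cc(OCc4ccccc4)cc3OCc3ccccc3)O)ccc2OCc2ccccc2)c1 | intermediate
12 | (2S,2''S)-5,7,4',5'',7'',4'''-hexakis(benzyloxy)-3',3'''-biflavan | C1C[C@@H](c2ccc(OCc6ccccc6)c(-c3cc([C@H]4Oc5cc(OCc6ccccc6)cc(OCc6ccccc6)c5CC4)ccc3OCc6ccccc6)c2)Oc2cc(OCc3ccccc3)cc(OCc3ccccc3)c21 | intermediate
13 | (2S,2''S)-5,7,4',5'',7'',4'''-hexakis(benzyloxy)-3',3'''-biflavan-4,4''-diol, mixture of epimers at C4 and C4'' | OC1C[C@@H](c2ccc(OCc6ccccc6)c(-c3cc([C@H]4Oc5cc(OCc6ccccc6)cc(OCc6ccccc6)c5C(O)C4)ccc3OCc6ccccc6)c2)Oc2cc(OCc3ccccc3)cc(OCc3ccccc3)c21 | intermediate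
14 | (2S,2''S)-5,7,4',5'',7'',4'''-hexakis(benzyloxy)-3',3'''-biflavanone (hexa-O-benzyl-3',3'''-binaringenin) | O=C1C[C@@H](c2ccc(OCc6ccccc6)c(-c3cc([C@H]4Oc5cc(OCc6ccccc6)cc(OCc6ccccc6)c5C(=O)C4)ccc3OCc6ccccc6)c2)Oc2cc(OCc3ccccc3)cc(OCc3ccccc3)c21 | intermediate
15 | mono(trimethylsilyl enol ether) of 14: one unit is the (2''S)-4''-(trimethylsilyloxy)flav-3''-ene, the other the unchanged (2S)-flavanone (formed in situ) | O=C1C[C@@H](c2ccc(OCc6ccccc6)c(-c3cc([C@H]4Oc5cc(OCc6ccccc6)cc(OCc6ccccc6)c5C(O[Si](C)(C)C)=C4)ccc3OCc6ccccc6)c2)Oc2cc(OCc3ccccc3)cc(OCc3ccccc3)c21 | intermediate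
16 | 3'',4''-epoxy-4''-(trimethylsilyloxy) derivative of 15, oxirane on the face opposite to the C2'' aryl group (formed in situ) | O=C1C[C@@H](c2ccc(OCc6ccccc6)c(-c3cc([C@H]4Oc5cc(OCc6ccccc6)cc(OCc6ccccc6)c5[C@]7(O[Si](C)(C)C)O[C@@H]74)ccc3OCc6ccccc6)c2)Oc2cc(OCc3ccccc3)cc(OCc3ccccc3)c21 | intermediate
17 | hexa-O-benzyl ether of the target: (2S)-5,7,4'-tris(benzyloxy)flavanone joined 3'–3''' to (2''R,3''R)-5'',7'',4'''-tris(benzyloxy)-3''-hydroxyflavanone | O=C1C[C@@H](c2ccc(OCc6ccccc6)c(-c3cc([C@H]4Oc5cc(OCc6ccccc6)cc(OCc6ccccc6)c5C(=O)[C@@H]4O)ccc3OCc6ccccc6)c2)Oc2cc(OCc3ccccc3)cc(OCc3ccccc3)c21 | intermediate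
18 | (2R,3R)-2-{3-[5-((2S)-5,7-dihydroxy-4-oxochroman-2-yl)-2-hydroxyphenyl]-4-hydroxyphenyl}-3,5,7-trihydroxychroman-4-one ((2S)-naringenin-(3'→3''')-(2R,3R)-aromadendrin) | O=C1C[C@@H](c2ccc(O)c(-c3cc([C@H]4Oc5cc(O)cc(O)c5C(=O)[C@@H]4O)ccc3O)c2)Oc2cc(O)cc(O)c21 | target

## Step count and risk

Total step count: 13. Longest linear sequence: 11 steps (from 5 through steps 3–13; the branch from 1 through steps 1, 2 and 6–13 has 10 steps).

**Step 9 (key step).** The most likely failure is β-hydride elimination of the benzylic palladium alkoxide outrunning C–O reductive elimination. That would oxidise the carbinol back to the ketone and replace the ring A bromine by hydrogen; if it were reversible it could also erode the configuration at C2. The risk is real because a benzylic alkoxide gives a conjugated ketone and because two closures must succeed in one molecule.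
Fallback: close the other ring C bond, C2–O1, by substitution with inversion. Setting out from 10, transfer hydrogenation with RuCl(p-cymene)[(R,R)-TsDPEN] would give the (1R,1'R)-diol F1. Miyaura borylation of both ring A bromides (B2pin2, PdCl2(dppf), KOAc) would give the bis(pinacol boronate) F2, and oxidation with NaBO3 the bis-phenol F3. Twofold Mitsunobu cyclisation (PPh3, DIAD) would invert both carbinol centres and return to the route at 12.

**Step 10.** Hydride abstraction may occur at C2 instead of C4, which opens ring C. Alternatively the C4 cation may lose H3 before water traps it, which leads on toward the flavylium oxidation level. Both are possible because a flavan without a C3 substituent lacks the inductive protection that flavan-3-ols have.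
Fallback: bring the C4 oxygen in with the carbon chain. Setting out from 8 and 4, a twofold lithium enolate aldol addition (LDA, THF, −78 °C, no dehydration) would give the bis(β-hydroxy ketone) F4. Silylation (TBSOTf, 2,6-lutidine) would give the bis(silyl ether) F5, transfer hydrogenation as in step 8 the (1S,1'S)-diol F6, and palladium-catalysed etherification as in step 9 the 4,4''-bis(silyloxy)biflavan F7. Fluoride (TBAF) would then return to the route at 13.

**Step 12.** The two ketones are identical and remote, so enolisation distributes statistically over none, one and both units. In addition, enolisation of a flavanone can trigger retro-oxa-Michael ring opening with loss of the C2 configuration, and facial selectivity of the epoxidation could be incomplete.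
Fallback: avoid enol chemistry altogether. Setting out from 13, dehydration of one benzylic alcohol (limiting MsCl, Et3N) would give the mono flav-3-ene F8. Dihydroxylation (OsO4 cat., NMO) anti to the C2'' aryl group would give the 2'',3''-trans-3'',4''-cis triol F9, and MnO2 would oxidise only the two benzylic C4 hydroxyls, returning to the route at 17. This fallback removes the ring-opening risk but not the statistical choice; a non-statistical solution would need an unsymmetrical biaryl and a much longer early sequence.

**Step 7.** Conjugate hydride delivery to a β-carbon that carries a doubly ortho-substituted aryl group may be slow, leaving mono-reduced material or allowing 1,2-reduction.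
Fallback: setting out from 9, homogeneous hydrogenation of the two enone double bonds with RhCl(PPh3)3 and H2 in benzene/EtOH works by alkene insertion instead of hydride addition and spares aryl bromides and benzyl ethers. It returns to the route at 10 and makes no new compound (F0).

## Further compounds

F1 | step 9 | (1R,1'R)-1,1'-[6,6'-bis(benzyloxy)biphenyl-3,3'-diyl]bis{3-[2,4-bis(benzyloxy)-6-bromophenyl]propan-1-ol} | O[C@H](CCc1c(Br)cc(OCc2ccccc2)cc1OCc1ccccc1)c1ccc(OCc2ccccc2)c(-c2cc([C@@H](CCc3c(Br)cc(OCc4ccccc4)cc3OCc3ccccc3)O)ccc2OCc2ccccc2)c1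
F2 | step 9 | (1R,1'R)-bis(pinacol boronate): F1 with both ring A bromines replaced by 4,4,5,5-tetramethyl-1,3,2-dioxaborolan-2-yl | O[C@H](CCc1c(B2OC(C)(C)C(C)(C)O2)cc(OCc2ccccc2)cc1OCc1ccccc1)c1ccc(OCc2ccccc2)c(-c2cc([C@@H](CCc3c(B4OC(C)(C)C(C)(C)O4)cc(OCc4ccccc4)cc3OCc3ccccc3)O)ccc2OCc2ccccc2)c1
F3 | step 9 | (1R,1'R)-bis-phenol: F1 with both ring A bromines replaced by hydroxyl | O[C@H](CCc1c(O)cc(OCc2ccccc2)cc1OCc1ccccc1)c1ccc(OCc2ccccc2)c(-c2cc([C@@H](CCc3c(O)cc(OCc4ccccc4)cc3OCc3ccccc3)O)ccc2OCc2ccccc2)c1
F4 | step 10 | 1,1'-[6,6'-bis(benzyloxy)biphenyl-3,3'-diyl]bis{3-[2,4-bis(benzyloxy)-6-bromophenyl]-3-hydroxypropan-1-one}, mixture of carbinol epimers | O=C(CC(O)c1c(Br)cc(OCc2ccccc2)cc1OCc1ccccc1)c1ccc(OCc2ccccc2)c(-c2cc(C(=O)CC(O)c3c(Br)cc(OCc4ccccc4)cc3OCc3ccccc3)ccc2OCc2ccccc2)c1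
F5 | step 10 | bis(tert-butyldimethylsilyl ether) of F4 | O=C(CC(O[Si](C)(C)C(C)(C)C)c1c(Br)cc(OCc2ccccc2)cc1OCc1ccccc1)c1ccc(OCc2ccccc2)c(-c2cc(C(=O)CC(O[Si](C)(C)C(C)(C)C)c3c(Br)cc(OCc4ccccc4)cc3OCc3ccccc3)ccc2OCc2ccccc2)c1
F6 | step 10 | (1S,1'S)-diol from F5, silyloxy carbons as epimer mixture | O[C@@H](CC(O[Si](C)(C)C(C)(C)C)c1c(Br)cc(OCc2ccccc2)cc1OCc1ccccc1)c1ccc(OCc2ccccc2)c(-c2cc([C@H](CC(O[Si](C)(C)C(C)(C)C)c3c(Br)cc(OCc4ccccc4)cc3OCc3ccccc3)O)ccc2OCc2ccccc2)c1
F7 | step 10 | (2S,2''S)-hexakis(benzyloxy)-4,4''-bis(tert-butyldimethylsilyloxy)-3',3'''-biflavan, epimers at C4 and C4'' | CC(C)(C)[Si](C)(C)OC1C[C@@H](c2ccc(OCc6ccccc6)c(-c3cc([C@H]4Oc5cc(OCc6ccccc6)cc(OCc6ccccc6)c5C(O[Si](C)(C)C(C)(C)C)C4)ccc3OCc6ccccc6)c2)Oc2cc(OCc3ccccc3)cc(OCc3ccccc3)c21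
F8 | step 12 | mono flav-3-ene: one unit of 13 dehydrated to the (2''S)-flav-3''-ene, the other still the flavan-4-ol | OC1C[C@@H](c2ccc(OCc6ccccc6)c(-c3cc([C@H]4Oc5cc(OCc6ccccc6)cc(OCc6ccccc6)c5C=C4)ccc3OCc6ccccc6)c2)Oc2cc(OCc3ccccc3)cc(OCc3ccccc3)c21
F9 | step 12 | triol: (2''R,3''S,4''S)-2'',3''-trans-3'',4''-cis-flavan-3'',4''-diol unit joined to the (2S)-flavan-4-ol unit | OC1C[C@@H](c2ccc(OCc6ccccc6)c(-c3cc([C@H]4Oc5cc(OCc6ccccc6)cc(OCc6ccccc6)c5[C@H](O)[C@@H]4O)ccc3OCc6ccccc6)c2)Oc2cc(OCc3ccccc3)cc(OCc3ccccc3)c21
F0 | step 7 | none | none
A1 | alternative 1 | bis-chalcone with MOM-protected 2'-hydroxyls | O=C(/C=C/c1ccc(OCc6ccccc6)c(-c2cc(/C=C/C(=O)c3c(OCOC)cc(OCc6ccccc6)cc3OCc6ccccc6)ccc2OCc6ccccc6)c1)c1c(OCOC)cc(OCc2ccccc2)cc1OCc1ccccc1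
A2 | alternative 1 | bis[(αR,βS)-epoxy ketone] | O=C([C@@H]1O[C@H]1c1ccc(OCc6ccccc6)c(-c2cc([C@@H]3O[C@H]3C(=O)c3c(OCOC)cc(OCc6ccccc6)cc3OCc6ccccc6)ccc2OCc6ccccc6)c1)c1c(OCOC)cc(OCc2ccccc2)cc1OCc1ccccc1
A3 | alternative 1 | hexa-O-benzyl bis[(2R,3R)-dihydroflavonol], the doubly hydroxylated dimer | O=C1[C@H](O)[C@@H](c2ccc(OCc6ccccc6)c(-c3cc([C@H]4Oc5cc(OCc6ccccc6)cc(OCc6ccccc6)c5C(=O)[C@@H]4O)ccc3OCc6ccccc6)c2)Oc2cc(OCc3ccccc3)cc(OCc3ccccc3)c21
A4 | alternative 2 | [6,6'-bis(benzyloxy)biphenyl-3,3'-diyl]diboronic acid | OB(O)c1ccc(OCc2ccccc2)c(-c2cc(B(O)O)ccc2OCc2ccccc2)c1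
A5 | alternative 2 | 5,7-bis(benzyloxy)-4H-chromen-4-one | O=c1ccoc2cc(OCc3ccccc3)cc(OCc3ccccc3)c12
A6 | alternative 2 | hexa-O-benzyl-(2S,2''S)-3',3'''-binaringenin (identical with 14) | O=C1C[C@@H](c2ccc(OCc6ccccc6)c(-c3cc([C@H]4Oc5cc(OCc6ccccc6)cc(OCc6ccccc6)c5C(=O)C4)ccc3OCc6ccccc6)c2)Oc2cc(OCc3ccccc3)cc(OCc3ccccc3)c21
A7 | alternative 3 | bis(diazoketone): each ring A carries a diazoacetyl group ortho to the benzylic ether oxygen and two silyloxy groups | [N-]=[N+]=CC(=O)c1c(OCc2ccc(OCc6ccccc6)c(-c3cc(COc4cc(O[Si](C)(C)C(C)(C)C)cc(O[Si](C)(C)C(C)(C)C)c4C(=O)C=[N+]=[N-])ccc3OCc6ccccc6)c2)cc(O[Si](C)(C)C(C)(C)C)cc1O[Si](C)(C)C(C)(C)C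
A8 | alternative 3 | 4',4'''-di-O-benzyl-5,7,5'',7''-tetra-O-(tert-butyldimethylsilyl)-(2S,2''S)-3',3'''-binaringenin | O=C1C[C@@H](c2ccc(OCc6ccccc6)c(-c3cc([C@H]4Oc5cc(O[Si](C)(C)C(C)(C)C)cc(O[Si](C)(C)C(C)(C)C)c5C(=O)C4)ccc3OCc6ccccc6)c2)Oc2cc(O[Si](C)(C)C(C)(C)C)cc(O[Si](C)(C)C(C)(C)C)c21
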